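## Retrosynthetic overview

1. Target ⇐ hexabenzylated 4-aryl-2H-chromene / flavan-3-ol: one H2/Pd step removes the benzyl groups and reduces the ring C alkene trans to the C2 aryl group, setting upper C4.
2. Lower 2R,3R (cis) pair ⇐ flavan-3-one, by transfer hydrogenation run as a dynamic kinetic resolution.
3. Key disconnection: both C4–C4a bonds (upper ring C and lower ring F) back to one bis(aryl propargyl ether). One gold-catalysed operation closes ring F (alkyne oxidation, carbene C–H functionalisation to the chroman-3-one) and ring C (6-endo hydroarylation to the 2H-chromene).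
4. Both O1–C2 bonds ⇐ Mitsunobu etherifications of propargylic alcohols; upper C2 ⇐ asymmetric alkynylation of 4-(benzyloxy)benzaldehyde.
5. The interflavan C4–C6 bond is the C–C bond made by para-formylation of symmetric 3,5-bis(benzyloxy)phenol (CHO → alkyne), so the 4→6 regiochemistry is fixed by symmetry. Ring order: F, then C, in the same step.

Assumption: upper unit = rings A, C, B and lower (epiafzelechin) unit = rings D, F, E, each with flavan numbering; the ligand and catalyst enantiomers written are those expected to give the required sense and the antipode is used if the opposite sense is found.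

## Route

Step 1
Reactants: 1 3,5-bis(benzyloxy)phenol
Product: 3 2,6-bis(benzyloxy)-4-hydroxybenzaldehyde, via iminium chloride 2 (not isolated)
Conditions: POCl3, DMF, MeCN, 0 °C to rt; then H2O, 50 °C
Reagents that add atoms: N,N-dimethylformamide, CN(C)C=O; water, O
Why: Vilsmeier–Haack formylation of the electron-rich phenol goes mainly para to the free OH, between the two benzyloxy groups (the minor ortho aldehyde is removed by chromatography), so the carbon that becomes upper C4 is bonded to the future C6 of ring D while ring D is still symmetric.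

Step 2
Reactants: 4 ethynyltri(propan-2-yl)silane; 5 4-(benzyloxy)benzaldehyde
Product: 7 rac-1-[4-(benzyloxy)phenyl]-3-[tri(propan-2-yl)silyl]prop-2-yn-1-ol, via lithium (triisopropylsilyl)acetylide 6 (not isolated)
Conditions: n-BuLi, THF, −78 °C; then 5, −78 to 0 °C; then H2O
Reagents that add atoms: none
Why: 1,2-addition of a lithium acetylide to an aryl aldehyde gives the propargylic alcohol, made racemic on purpose because this carbon (later lower C2) is equilibrated and set in step 9.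

Step 3
Reactants: 3 2,6-bis(benzyloxy)-4-hydroxybenzaldehyde; 7 rac-1-[4-(benzyloxy)phenyl]-3-[tri(propan-2-yl)silyl]prop-2-yn-1-ol
Product: 8 rac-2,6-bis(benzyloxy)-4-({1-[4-(benzyloxy)phenyl]-3-[tri(propan-2-yl)silyl]prop-2-yn-1-yl}oxy)benzaldehyde
Conditions: PPh3, DIAD, THF, 0 °C to rt
Reagents that add atoms: none
Why: Mitsunobu etherification of the only free phenol (made more acidic by the para formyl group) with the secondary propargylic alcohol forms the O1–C2 bond of the lower unit, and the centre stays racemic.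

Step 4
Reactants: 8 rac-2,6-bis(benzyloxy)-4-({1-[4-(benzyloxy)phenyl]-3-[tri(propan-2-yl)silyl]prop-2-yn-1-yl}oxy)benzaldehyde
Product: 9 rac-1,3-bis(benzyloxy)-2-ethynyl-5-({1-[4-(benzyloxy)phenyl]-3-[tri(propan-2-yl)silyl]prop-2-yn-1-yl}oxy)benzene
Conditions: dimethyl (1-diazo-2-oxopropyl)phosphonate, K2CO3, MeOH/THF, 0 °C to rt
Reagents that add atoms: dimethyl (1-diazo-2-oxopropyl)phosphonate, CC(=O)C(=[N+]=[N-])P(=O)(OC)OC
Why: Seyferth–Gilbert homologation in its Bestmann–Ohira form turns the non-enolisable aryl aldehyde into the terminal aryl alkyne (future upper C4 and C3) under K2CO3/MeOH, which leaves the triisopropylsilyl alkyne and the ethers intact.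

Step 5
Reactants: 9 rac-1,3-bis(benzyloxy)-2-ethynyl-5-({1-[4-(benzyloxy)phenyl]-3-[tri(propan-2-yl)silyl]prop-2-yn-1-yl}oxy)benzene; 5 4-(benzyloxy)benzaldehyde
Product: 11 (1S)-1-[4-(benzyloxy)phenyl]-3-[2,6-bis(benzyloxy)-4-({1-[4-(benzyloxy)phenyl]-3-[tri(propan-2-yl)silyl]prop-2-yn-1-yl}oxy)phenyl]prop-2-yn-1-ol, via alkynyl(methyl)zinc 10 (not isolated)
Conditions: Me2Zn, (R,R)-ProPhenol (20 mol%), Ph3P=O (40 mol%), toluene, 0 °C; then 5, 0 °C to rt; then H2O
Reagents that add atoms: none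
Why: catalytic asymmetric alkynylation of an aryl aldehyde by an alkynylzinc under the dinuclear zinc–ProPhenol catalyst sets the new carbinol centre as S by ligand control, while the silyl-capped alkyne of the lower arm cannot be zincated.

Step 6
Reactants: 11 (1S)-1-[4-(benzyloxy)phenyl]-3-[2,6-bis(benzyloxy)-4-({1-[4-(benzyloxy)phenyl]-3-[tri(propan-2-yl)silyl]prop-2-yn-1-yl}oxy)phenyl]prop-2-yn-1-ol; 12 3-(benzyloxy)phenol
Product: 13 1,3-bis(benzyloxy)-2-{(3R)-3-[4-(benzyloxy)phenyl]-3-[3-(benzyloxy)phenoxy]prop-1-yn-1-yl}-5-({1-[4-(benzyloxy)phenyl]-3-[tri(propan-2-yl)silyl]prop-2-yn-1-yl}oxy)benzene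
Conditions: PPh3, DIAD, toluene, −20 to 0 °C
Reagents that add atoms: none
Why: Mitsunobu etherification goes by SN2 inversion, so the (S)-alcohol gives the (R)-aryl ether (the upper O1–C2 bond, with the configuration that becomes 2S after ring closure), and low temperature in toluene suppresses ionisation of the benzylic propargylic oxyphosphonium.

Step 7
Reactants: 13 1,3-bis(benzyloxy)-2-{(3R)-3-[4-(benzyloxy)phenyl]-3-[3-(benzyloxy)phenoxy]prop-1-yn-1-yl}-5-({1-[4-(benzyloxy)phenyl]-3-[tri(propan-2-yl)silyl]prop-2-yn-1-yl}oxy)benzene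
Product: 14 1,3-bis(benzyloxy)-2-{(3R)-3-[4-(benzyloxy)phenyl]-3-[3-(benzyloxy)phenoxy]prop-1-yn-1-yl}-5-({1-[4-(benzyloxy)phenyl]prop-2-yn-1-yl}oxy)benzene
Conditions: Bu4NF, THF, 0 °C; then H2O
Reagents that add atoms: none
Why: fluoride-mediated protodesilylation of the alkynylsilane frees the terminal alkyne needed for the oxidation in step 8 without touching the aryl and benzyl ethers.

Step 8
Reactants: 14 1,3-bis(benzyloxy)-2-{(3R)-3-[4-(benzyloxy)phenyl]-3-[3-(benzyloxy)phenoxy]prop-1-yn-1-yl}-5-({1-[4-(benzyloxy)phenyl]prop-2-yn-1-yl}oxy)benzene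
Product: 16 (2RS)-5,7-bis(benzyloxy)-2-[4-(benzyloxy)phenyl]-6-{(2S)-7-(benzyloxy)-2-[4-(benzyloxy)phenyl]-2H-chromen-4-yl}-2H-chromen-3(4H)-one, via monocyclised chroman-3-one 15 (not isolated)
Conditions: [(Me4tBuXPhos)Au]NTf2 (5 mol%), 2,6-dibromopyridine N-oxide (1.3 equiv), ClCH2CH2Cl, rt, then 50 °C
Reagents that add atoms: 2,6-dibromopyridine N-oxide, [O-][n+]1c(Br)cccc1Br
Why: Proposed new method: one cationic monovalent gold catalyst runs two known alkyne activations in one flask — the terminal alkyne is oxidised by the N-oxide to an α-oxo carbene bound to LAu+ that is trapped by either of the two equivalent ortho C–H positions of ring D to close ring F as chroman-3-one 15 (closest known reaction: gold-catalysed oxidative cyclisation of aryl propargyl ethers to chroman-3-ones), and the internal aryl alkyne, which is oxidised far more slowly, undergoes 6-endo-dig hydroarylation by the ring A carbon para to the benzyloxy group to close ring C as the 4-aryl-2H-chromene (closest known reaction: gold- or platinum-catalysed cyclisation of aryl propargyl ethers to 2H-chromenes); upper C2 is not touched and keeps its configuration (R in the ether reads S in the chromene only through a change of CIP priorities), and lower C2 is formed as a mixture that step 9 resolves.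

Step 9
Reactants: 16 (2RS)-5,7-bis(benzyloxy)-2-[4-(benzyloxy)phenyl]-6-{(2S)-7-(benzyloxy)-2-[4-(benzyloxy)phenyl]-2H-chromen-4-yl}-2H-chromen-3(4H)-one
Product: 17 (2R,3R)-5,7-bis(benzyloxy)-2-[4-(benzyloxy)phenyl]-6-{(2S)-7-(benzyloxy)-2-[4-(benzyloxy)phenyl]-2H-chromen-4-yl}-3,4-dihydro-2H-chromen-3-ol
Conditions: RuCl[(R,R)-TsDPEN](p-cymene) (2 mol%), HCO2H/Et3N (5:2), CH2Cl2, 30 °C
Reagents that add atoms: none
Why: Proposed new method: Noyori–Ikariya asymmetric transfer hydrogenation run as a dynamic kinetic resolution — lower C2 is α to the ketone, benzylic and α-oxygenated, so Et3N epimerises it faster than the ruthenium hydride reduces the ketone, and the catalyst reduces the (2R)-ketone selectively with hydride delivered trans to the C2 aryl group to give the 2,3-cis (2R,3R) alcohol (closest known reaction: transfer-hydrogenative dynamic kinetic resolution of α-aryl and α-alkoxy cyclic ketones such as 2-arylcyclohexanones and 3-arylchroman-4-ones to the cis alcohols).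

Step 10
Reactants: 17 (2R,3R)-5,7-bis(benzyloxy)-2-[4-(benzyloxy)phenyl]-6-{(2S)-7-(benzyloxy)-2-[4-(benzyloxy)phenyl]-2H-chromen-4-yl}-3,4-dihydro-2H-chromen-3-ol
Product: 18 (2R,3R)-6-[(2S,4S)-7-hydroxy-2-(4-hydroxyphenyl)-3,4-dihydro-2H-chromen-4-yl]-2-(4-hydroxyphenyl)-3,4-dihydro-2H-chromene-3,5,7-triol (CNP0167324.1)
Conditions: H2 (3 atm), Pd(OH)2/C, THF/MeOH, rt
Reagents that add atoms: none
Why: heterogeneous catalytic hydrogenation adds H2 to the C3=C4 bond of ring C from the face opposite the C2 aryl group, which sets upper C4 as S (2,4-cis), and hydrogenolysis removes the five benzyl ethers in the same flask.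

## Compound list

1 | 3,5-bis(benzyloxy)phenol | Oc1cc(OCc2ccccc2)cc(OCc2ccccc2)c1 | starting material
2 | N-{[2,6-bis(benzyloxy)-4-hydroxyphenyl]methylidene}-N-methylmethanaminium chloride | C[N+](C)=Cc1c(OCc2ccccc2)cc(O)cc1OCc1ccccc1.[Cl-] | intermediate
3 | 2,6-bis(benzyloxy)-4-hydroxybenzaldehyde | O=Cc1c(OCc2ccccc2)cc(O)cc1OCc1ccccc1 | intermediate
4 | ethynyltri(propan-2-yl)silane | C#C[Si](C(C)C)(C(C)C)C(C)C | starting material
5 | 4-(benzyloxy)benzaldehyde | O=Cc1ccc(OCc2ccccc2)cc1 | starting material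
6 | lithium (triisopropylsilyl)acetylide | [Li]C#C[Si](C(C)C)(C(C)C)C(C)C | intermediate
7 | rac-1-[4-(benzyloxy)phenyl]-3-[tri(propan-2-yl)silyl]prop-2-yn-1-ol | OC(C#C[Si](C(C)C)(C(C)C)C(C)C)c1ccc(OCc2ccccc2)cc1 | intermediate
8 | rac-2,6-bis(benzyloxy)-4-({1-[4-(benzyloxy)phenyl]-3-[tri(propan-2-yl)silyl]prop-2-yn-1-yl}oxy)benzaldehyde | O=Cc1c(OCc2ccccc2)cc(OC(C#C[Si](C(C)C)(C(C)C)C(C)C)c2ccc(OCc3ccccc3)cc2)cc1OCc1ccccc1 | intermediate
9 | rac-1,3-bis(benzyloxy)-2-ethynyl-5-({1-[4-(benzyloxy)phenyl]-3-[tri(propan-2-yl)silyl]prop-2-yn-1-yl}oxy)benzene | C#Cc1c(OCc2ccccc2)cc(OC(C#C[Si](C(C)C)(C(C)C)C(C)C)c2ccc(OCc3ccccc3)cc2)cc1OCc1ccccc1 | intermediate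
10 | ({2,6-bis(benzyloxy)-4-[(1-[4-(benzyloxy)phenyl]-3-[tri(propan-2-yl)silyl]prop-2-yn-1-yl)oxy]phenyl}ethynyl)(methyl)zinc | C[Zn]C#Cc1c(OCc2ccccc2)cc(OC(C#C[Si](C(C)C)(C(C)C)C(C)C)c2ccc(OCc3ccccc3)cc2)cc1OCc1ccccc1 | intermediate
11 | (1S)-1-[4-(benzyloxy)phenyl]-3-[2,6-bis(benzyloxy)-4-({1-[4-(benzyloxy)phenyl]-3-[tri(propan-2-yl)silyl]prop-2-yn-1-yl}oxy)phenyl]prop-2-yn-1-ol (1:1 epimers at the racemic ether carbon of the lower arm) | c1ccccc1COc1ccc([C@H](O)C#Cc2c(OCc3ccccc3)cc(OC(C#C[Si](C(C)C)(C(C)C)C(C)C)c3ccc(OCc4ccccc4)cc3)cc2OCc2ccccc2)cc1 | intermediate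
12 | 3-(benzyloxy)phenol | Oc1cccc(OCc2ccccc2)c1 | starting material
13 | 1,3-bis(benzyloxy)-2-{(3R)-3-[4-(benzyloxy)phenyl]-3-[3-(benzyloxy)phenoxy]prop-1-yn-1-yl}-5-({1-[4-(benzyloxy)phenyl]-3-[tri(propan-2-yl)silyl]prop-2-yn-1-yl}oxy)benzene (lower ether carbon racemic) | c1ccccc1COc1ccc([C@@H](Oc2cccc(OCc3ccccc3)c2)C#Cc2c(OCc3ccccc3)cc(OC(C#C[Si](C(C)C)(C(C)C)C(C)C)c3ccc(OCc4ccccc4)cc3)cc2OCc2ccccc2)cc1 | intermediate
14 | 1,3-bis(benzyloxy)-2-{(3R)-3-[4-(benzyloxy)phenyl]-3-[3-(benzyloxy)phenoxy]prop-1-yn-1-yl}-5-({1-[4-(benzyloxy)phenyl]prop-2-yn-1-yl}oxy)benzene (lower ether carbon racemic) | c1ccccc1COc1ccc([C@@H](Oc2cccc(OCc3ccccc3)c2)C#Cc2c(OCc3ccccc3)cc(OC(C#C)c3ccc(OCc4ccccc4)cc3)cc2OCc2ccccc2)cc1 | intermediate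
15 | (2RS)-5,7-bis(benzyloxy)-2-[4-(benzyloxy)phenyl]-6-{(3R)-3-[4-(benzyloxy)phenyl]-3-[3-(benzyloxy)phenoxy]prop-1-yn-1-yl}-2H-chromen-3(4H)-one | c1ccccc1COc1ccc([C@@H](Oc2cccc(OCc3ccccc3)c2)C#Cc2c(OCc3ccccc3)cc3c(c2OCc2ccccc2)CC(=O)C(c2ccc(OCc4ccccc4)cc2)O3)cc1 | intermediate
16 | (2RS)-5,7-bis(benzyloxy)-2-[4-(benzyloxy)phenyl]-6-{(2S)-7-(benzyloxy)-2-[4-(benzyloxy)phenyl]-2H-chromen-4-yl}-2H-chromen-3(4H)-one | c1ccccc1COc1ccc([C@@H]2C=C(c3c(OCc4ccccc4)cc4c(c3OCc3ccccc3)CC(=O)C(c3ccc(OCc5ccccc5)cc3)O4)c3ccc(OCc4ccccc4)cc3O2)cc1 | intermediate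
17 | (2R,3R)-5,7-bis(benzyloxy)-2-[4-(benzyloxy)phenyl]-6-{(2S)-7-(benzyloxy)-2-[4-(benzyloxy)phenyl]-2H-chromen-4-yl}-3,4-dihydro-2H-chromen-3-ol | c1ccccc1COc1ccc([C@@H]2C=C(c3c(OCc4ccccc4)cc4c(c3OCc3ccccc3)C[C@@H](O)[C@@H](c3ccc(OCc5ccccc5)cc3)O4)c3ccc(OCc4ccccc4)cc3O2)cc1 | intermediate
18 | (2R,3R)-6-[(2S,4S)-7-hydroxy-2-(4-hydroxyphenyl)-3,4-dihydro-2H-chromen-4-yl]-2-(4-hydroxyphenyl)-3,4-dihydro-2H-chromene-3,5,7-triol (CNP0167324.1) | Oc1ccc([C@@H]2C[C@H](c3c(O)cc4c(c3O)C[C@@H](O)[C@@H](c3ccc(O)cc3)O4)c3ccc(O)cc3O2)cc1 | target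

## Step count and risks

Total steps: 10. Longest linear sequence: 9 (steps 1, 3, 4, 5, 6, 7, 8, 9, 10; step 2 is a side branch).

The three steps most likely to fail:

Step 8 is the highest risk. The lower arm may undergo plain hydroarylation instead of oxidation, the N-oxide may attack the internal alkyne, and ring A may close partly ortho to the benzyloxy group. The fallback separates the two events and drops the oxidant. It sets out from 14: the same gold catalyst without N-oxide gives double 6-endo hydroarylation to the bis(2H-chromene) F1. 9-BBN then NaBO3 hydroborates only the less hindered, disubstituted C3=C4 bond of the lower chromene, from the face opposite the C2 aryl group, to give the 2,3-trans flavan-3-ol F2. Dess–Martin periodinane oxidises F2 to the ketone, and the route is rejoined at 16.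

Step 9 may give low selectivity, because the ketone is not conjugated to an arene and the catalyst must tell the two α-carbons apart. The fallback replaces catalyst control by diastereomer separation with recycling. It sets out from 16: LiBH(s-Bu)3 in THF at −78 °C reduces trans to the C2 aryl group and gives the two 2,3-cis alcohols, 17 and its lower-unit (2S,3S) diastereomer F3. These are diastereomers because the upper unit is a single enantiomer, so chromatography separates them. F3 is oxidised back to 16 with Dess–Martin periodinane and recycled, and the route continues at 17.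

Step 6 may lose enantiopurity, because the 4-benzyloxybenzylic propargylic oxyphosphonium can ionise, and SN2′ attack would give an allene. The fallback forms the C–O bond on the aryl side with retention. It sets out from 9: step 5 is run with the antipodal ligand to give the (R)-alcohol F4. Its sodium alkoxide (NaH, toluene, 0 °C) is O-arylated by the diaryliodonium salt [3-(benzyloxy)phenyl](2,4,6-trimethylphenyl)iodonium trifluoromethanesulfonate F5, made beforehand from 1-(benzyloxy)-3-iodobenzene, mCPBA, TfOH and mesitylene. The carbinol C–O bond is never broken, so the route is rejoined at 13.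

Further compounds

F1 | step 8 | (2RS)-5,7-bis(benzyloxy)-2-[4-(benzyloxy)phenyl]-6-{(2S)-7-(benzyloxy)-2-[4-(benzyloxy)phenyl]-2H-chromen-4-yl}-2H-chromene | c1ccccc1COc1ccc([C@@H]2C=C(c3c(OCc4ccccc4)cc4c(c3OCc3ccccc3)C=CC(c3ccc(OCc5ccccc5)cc3)O4)c3ccc(OCc4ccccc4)cc3O2)cc1
F2 | step 8 | 2,3-trans-5,7-bis(benzyloxy)-2-[4-(benzyloxy)phenyl]-6-{(2S)-7-(benzyloxy)-2-[4-(benzyloxy)phenyl]-2H-chromen-4-yl}-3,4-dihydro-2H-chromen-3-ol (both lower-unit enantiomeric series) | c1ccccc1COc1ccc([C@@H]2C=C(c3c(OCc4ccccc4)cc4c(c3OCc3ccccc3)CC(O)C(c3ccc(OCc5ccccc5)cc3)O4)c3ccc(OCc4ccccc4)cc3O2)cc1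
F3 | step 9 | (2S,3S)-5,7-bis(benzyloxy)-2-[4-(benzyloxy)phenyl]-6-{(2S)-7-(benzyloxy)-2-[4-(benzyloxy)phenyl]-2H-chromen-4-yl}-3,4-dihydro-2H-chromen-3-ol | c1ccccc1COc1ccc([C@@H]2C=C(c3c(OCc4ccccc4)cc4c(c3OCc3ccccc3)C[C@H](O)[C@H](c3ccc(OCc5ccccc5)cc3)O4)c3ccc(OCc4ccccc4)cc3O2)cc1
F4 | step 6 | (1R)-1-[4-(benzyloxy)phenyl]-3-[2,6-bis(benzyloxy)-4-({1-[4-(benzyloxy)phenyl]-3-[tri(propan-2-yl)silyl]prop-2-yn-1-yl}oxy)phenyl]prop-2-yn-1-ol | c1ccccc1COc1ccc([C@@H](O)C#Cc2c(OCc3ccccc3)cc(OC(C#C[Si](C(C)C)(C(C)C)C(C)C)c3ccc(OCc4ccccc4)cc3)cc2OCc2ccccc2)cc1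
F5 | step 6 | [3-(benzyloxy)phenyl](2,4,6-trimethylphenyl)iodonium trifluoromethanesulfonate | Cc1cc(C)c([I+]c2cccc(OCc3ccccc3)c2)c(C)c1.[O-]S(=O)(=O)C(F)(F)F
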